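**Assumption:** ent-labdane numbering is used, α is the face of the C10 methyl (C20), and reagents are not numbered but are given with SMILES in each step.

**Retrosynthetic overview**
1. Target 19 ⇐ desilylation of 18 ⇐ Yamaguchi angeloylation of the 3α-ol 15 with angelic acid 16.
2. Ring A: C3 comes from NaBH4 reduction of a 3-ketone. The C4 quaternary centre comes from deformylation of keto-aldehyde 11 and a formaldehyde aldol of the resulting enolate, which swaps the axial CH2OH of andrographolide for an equatorial one.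
3. Side chain: the 13E-allylic silyl ether comes from the Z-enediol 6 (15-O-silylation, C16–OH to CH3), and 6 comes from butenolide 5.
4. Key step: butenolide 5 ⇐ andrographolide acetonide 2 by a Myers allylic diazene rearrangement (sigmatropic loss of N2). It forms the C12–H bond and moves the alkene into the lactone ring, which later fixes the 13E geometry.
5. No ring is formed. Rings A and B with C5, C9 and C10 are taken intact from andrographolide 1, and the lactone ring is opened.

**Route**

Step 1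
Reactants: 1 andrographolide
Product: 2 3,19-O-isopropylidene andrographolide
Conditions: 2,2-dimethoxypropane, PPTS (cat.), toluene–DMSO, 80 °C
Reagents that add atoms: 2,2-dimethoxypropane, COC(C)(C)OC
Why: Acid-catalysed transketalisation closes the six-membered 1,3-dioxane across the syn 3,19-diol and leaves only the allylic 14-OH free; no stereocentre is touched.

Step 2
Reactants: 2 3,19-O-isopropylidene andrographolide
Product: 5 3,19-O-isopropylidene-14-deoxyandrographolide, via sulfonylhydrazine Mitsunobu adduct 3 (not isolated), via allylic diazene 4 (not isolated)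
Conditions: PPh3, DEAD, 2-nitrobenzenesulfonohydrazide (NBSH), THF, −30 °C; then 23 °C
Reagents that add atoms: none
Why: Myers reductive 1,3-transposition: Mitsunobu displacement of the allylic 14-OH by NBSH, loss of sulfinic acid to the monoalkyl diazene, and concerted sigmatropic (retro-ene) loss of N2 deliver H to C12 and shift the alkene to C13=C14 inside the lactone ring; C14 stops being a stereocentre.

Step 3
Reactants: 5 3,19-O-isopropylidene-14-deoxyandrographolide
Product: 6 3,19-O-isopropylidene-ent-labda-8(17),13Z-diene-3α,15,16,19-tetraol (15,16-diol)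
Conditions: i-Bu2AlH (4 equiv), CH2Cl2, −78 → 0 °C; aq. KNaC4H4O6 work-up
Reagents that add atoms: none
Why: Exhaustive 1,2-reduction of the butenolide gives the Z-ene-1,4-diol whose geometry (C12 trans to C15) is inherited from the ring; acetonide and alkenes are inert.

Step 4
Reactants: 6 the 15,16-diol
Product: 7 15-O-TBDPS ether of 6 (16-OH free)
Conditions: TBDPSCl (1.05 equiv), imidazole, CH2Cl2, −20 → 0 °C
Reagents that add atoms: tert-butyldiphenylsilyl chloride, CC(C)(C)[Si](Cl)(c1ccccc1)c1ccccc1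
Why: Sterically controlled monosilylation: the bulky silyl chloride reacts faster at the 15-OH on the CH= carbon than at the 16-OH next to the fully substituted C13; the minor regioisomer is removed by chromatography.

Step 5
Reactants: 7 15-O-TBDPS ether (16-OH free)
Product: 9 15-O-TBDPS-3,19-O-isopropylidene-ent-labda-8(17),13E-diene-3α,15,19-triol, via allylic 16-mesylate 8 (not isolated)
Conditions: MsCl, Et3N, THF, −40 °C; then LiBHEt3, −40 → 0 °C
Reagents that add atoms: none
Why: Deoxygenation by direct SN2 hydride displacement of the primary allylic mesylate turns C16 into the C13 methyl without moving or isomerising the alkene, which is now 13E by CIP rules.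

Step 6
Reactants: 9 the acetonide
Product: 10 15-O-TBDPS-ent-labda-8(17),13E-diene-3α,15,19-triol
Conditions: AcOH–H2O–THF (3:1:1), 40 °C
Reagents that add atoms: none
Why: Mild acetal hydrolysis frees the 3,19-diol; the TBDPS ether and both alkenes tolerate aqueous acetic acid.

Step 7
Reactants: 10 the 3,19-diol
Product: 11 15-O-TBDPS-3-oxo-ent-labda-8(17),13E-dien-19-al
Conditions: Dess–Martin periodinane (2.5 equiv), NaHCO3, CH2Cl2, 0 → 23 °C
Reagents that add atoms: none
Why: Dess–Martin oxidation of both hydroxyls gives the β-keto aldehyde (quaternary C4, so no enolisation there) under buffered conditions that spare the alkenes and the silyl ether.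

Step 8
Reactants: 11 the keto-aldehyde
Product: 13 15-O-TBDPS-18-hydroxy-ent-labda-8(17),13E-dien-3-one, via lithium C3–C4 enolate 12 (not isolated)
Conditions: 11 added to LiOEt (1.05 equiv), THF, −78 → −20 °C; then HCHO (g, from cracked paraformaldehyde), −78 °C; AcOH quench
Reagents that add atoms: formaldehyde, C=O
Why: Retro-Claisen deformylation by ethoxide gives the C3–C4 lithium enolate regiospecifically, and its aldol addition to formaldehyde occurs on the β face, anti to the axial C10 methyl, so the new CH2OH is equatorial (4β) and the retained methyl axial (4α); C4 is set by substrate control.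

Step 9
Reactants: 13 the hydroxy ketone
Product: 14 18-O-TBS ether of 13
Conditions: TBSCl, imidazole, DMF, 23 °C
Reagents that add atoms: tert-butyldimethylsilyl chloride, CC(C)(C)[Si](C)(C)Cl
Why: Standard silylation of the only free (primary) hydroxyl, which also prevents retro-aldol loss of formaldehyde.

Step 10
Reactants: 14 the silyloxy ketone
Product: 15 18-O-TBS-15-O-TBDPS-ent-labda-8(17),13E-diene-3α,15,18-triol (3α-OH free)
Conditions: NaBH4, MeOH–THF, 0 °C
Reagents that add atoms: none
Why: Substrate-controlled hydride reduction: the α face of C3 is shielded by the axial C4 and C10 methyls, so hydride adds axially from the β face and gives the equatorial 3α-alcohol.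

Step 11
Reactants: 15 the 3α-ol; 16 angelic acid
Product: 18 3α-O-angeloyl-18-O-TBS-15-O-TBDPS-ent-labda-8(17),13E-diene-3α,15,18-triol, via mixed Yamaguchi anhydride 17 (not isolated)
Conditions: 16, 2,4,6-trichlorobenzoyl chloride, Et3N, toluene, 23 °C; then 15, 80 °C (no DMAP)
Reagents that add atoms: none
Why: Yamaguchi mixed-anhydride esterification acylates the hindered secondary alcohol at the less hindered angeloyl carbonyl, and omitting nucleophilic catalysts keeps the Z (angelate) geometry.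

Step 12
Reactants: 18 the bis-silyl angelate
Product: 19 3α-angeloyloxy-ent-labda-8(17),13E-diene-15,18-diol (target CNP0118197.1)
Conditions: HF·pyridine, pyridine–THF, 0 → 23 °C
Reagents that add atoms: none
Why: Fluoride desilylation removes both silyl ethers under buffered, non-basic conditions, which avoids 3→18 acyl migration and angelate-to-tiglate isomerisation.

**Compound list**

1 | andrographolide (ent-labdane: 3α,14,19-triol, 8(17),12E-diene, 16,15-olide) | C=C1CC[C@H]2[C@@](C)(CC[C@@H](O)[C@@]2(C)CO)[C@@H]1C/C=C1/C(=O)OC[C@H]1O | starting material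
2 | 3,19-O-isopropylidene andrographolide (1,3-dioxane across O3/O19, 14-OH free) | C=C1CC[C@H]2[C@@](C)(CC[C@H]3OC(C)(C)OC[C@@]23C)[C@@H]1C/C=C1/C(=O)OC[C@H]1O | intermediate
3 | Mitsunobu adduct: C14-inverted N-amino-N-(2-nitrophenylsulfonyl)amino derivative of 2 | C=C1CC[C@H]2[C@@](C)(CC[C@H]3OC(C)(C)OC[C@@]23C)[C@@H]1C/C=C1/C(=O)OC[C@@H]1N(N)S(=O)(=O)c1ccccc1[N+](=O)[O-] | intermediate (not isolated)
4 | allylic monoalkyl diazene (C14–N=NH) derived from 3 | C=C1CC[C@H]2[C@@](C)(CC[C@H]3OC(C)(C)OC[C@@]23C)[C@@H]1C/C=C1/C(=O)OC[C@@H]1N=N | intermediate (not isolated)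
5 | 3,19-O-isopropylidene-14-deoxyandrographolide (C12H2, C13=C14 butenolide) | C=C1CC[C@H]2[C@@](C)(CC[C@H]3OC(C)(C)OC[C@@]23C)[C@@H]1CCC1=CCOC1=O | intermediate
6 | 3,19-O-isopropylidene-ent-labda-8(17),13Z-diene-3α,15,16,19-tetraol (15,16-diol) | C=C1CC[C@H]2[C@@](C)(CC[C@H]3OC(C)(C)OC[C@@]23C)[C@@H]1CC/C(CO)=C/CO | intermediate
7 | 15-O-TBDPS ether of 6 (16-OH free) | C=C1CC[C@H]2[C@@](C)(CC[C@H]3OC(C)(C)OC[C@@]23C)[C@@H]1CC/C(CO)=C/CO[Si](c1ccccc1)(c1ccccc1)C(C)(C)C | intermediate
8 | 16-O-mesylate of 7 | C=C1CC[C@H]2[C@@](C)(CC[C@H]3OC(C)(C)OC[C@@]23C)[C@@H]1CC/C(COS(C)(=O)=O)=C/CO[Si](c1ccccc1)(c1ccccc1)C(C)(C)C | intermediate (not isolated)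
9 | 15-O-TBDPS-3,19-O-isopropylidene-ent-labda-8(17),13E-diene-3α,15,19-triol | C=C1CC[C@H]2[C@@](C)(CC[C@H]3OC(C)(C)OC[C@@]23C)[C@@H]1CC/C(C)=C/CO[Si](c1ccccc1)(c1ccccc1)C(C)(C)C | intermediate
10 | 15-O-TBDPS-ent-labda-8(17),13E-diene-3α,15,19-triol | C=C1CC[C@H]2[C@@](C)(CC[C@@H](O)[C@@]2(C)CO)[C@@H]1CC/C(C)=C/CO[Si](c1ccccc1)(c1ccccc1)C(C)(C)C | intermediate
11 | 15-O-TBDPS-3-oxo-ent-labda-8(17),13E-dien-19-al | C=C1CC[C@H]2[C@@](C)(CCC(=O)[C@@]2(C)C=O)[C@@H]1CC/C(C)=C/CO[Si](c1ccccc1)(c1ccccc1)C(C)(C)C | intermediate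
12 | lithium 15-O-TBDPS-19-nor-ent-labda-3,8(17),13E-trien-3-olate (C3–C4 enolate) | C=C1CC[C@H]2[C@@](C)(CCC([O-])=C2C)[C@@H]1CC/C(C)=C/CO[Si](c1ccccc1)(c1ccccc1)C(C)(C)C.[Li+] | intermediate (not isolated)
13 | 15-O-TBDPS-18-hydroxy-ent-labda-8(17),13E-dien-3-one (4β-CH2OH equatorial, 4α-CH3 axial) | C=C1CC[C@H]2[C@@](C)(CCC(=O)[C@]2(C)CO)[C@@H]1CC/C(C)=C/CO[Si](c1ccccc1)(c1ccccc1)C(C)(C)C | intermediate
14 | 18-O-TBS-15-O-TBDPS-18-hydroxy-ent-labda-8(17),13E-dien-3-one | C=C1CC[C@H]2[C@@](C)(CCC(=O)[C@]2(C)CO[Si](C)(C)C(C)(C)C)[C@@H]1CC/C(C)=C/CO[Si](c1ccccc1)(c1ccccc1)C(C)(C)C | intermediate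
15 | 18-O-TBS-15-O-TBDPS-ent-labda-8(17),13E-diene-3α,15,18-triol | C=C1CC[C@H]2[C@@](C)(CC[C@@H](O)[C@]2(C)CO[Si](C)(C)C(C)(C)C)[C@@H]1CC/C(C)=C/CO[Si](c1ccccc1)(c1ccccc1)C(C)(C)C | intermediate
16 | angelic acid, (Z)-2-methylbut-2-enoic acid | C/C=C(/C)C(=O)O | starting material
17 | angelic 2,4,6-trichlorobenzoic mixed anhydride | C/C=C(/C)C(=O)OC(=O)c1c(Cl)cc(Cl)cc1Cl | intermediate (not isolated)
18 | 3α-O-angeloyl-18-O-TBS-15-O-TBDPS-ent-labda-8(17),13E-diene-3α,15,18-triol | C=C1CC[C@H]2[C@@](C)(CC[C@@H](OC(=O)/C(C)=C\C)[C@]2(C)CO[Si](C)(C)C(C)(C)C)[C@@H]1CC/C(C)=C/CO[Si](c1ccccc1)(c1ccccc1)C(C)(C)C | intermediate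
19 | 3α-angeloyloxy-ent-labda-8(17),13E-diene-15,18-diol (CNP0118197.1) | C=C1CC[C@H]2[C@@](C)(CC[C@@H](OC(=O)/C(C)=C\C)[C@]2(C)CO)[C@@H]1CC/C(C)=C/CO | target

**Step count**
Total steps: 12. Longest linear sequence: 12 (from andrographolide 1; angelic acid 16 enters at step 11).

**Three steps most likely to fail, with fallbacks**

Step 2. The Mitsunobu displacement at the hindered allylic C14 may instead go SN2′ at C12 or eliminate to the 11,12-didehydro diene, and either path would not give the endocyclic butenolide. The fallback sets out from 2 and comes back at 5. Acetylation of 2 (Ac2O, DMAP, CH2Cl2, 0 °C) gives 14-O-acetyl-3,19-O-isopropylidene andrographolide F1. NaBH4 in THF–i-PrOH at 0 °C then adds hydride to C12 of the alkylidene lactone, and the enolate expels the C14 acetate, as in the hydride reduction of Morita–Baylis–Hillman acetates. This gives 5 without a pericyclic step.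

Step 4. The regioselectivity of the monosilylation rests only on a steric difference between two primary allylic hydroxyls and may be modest. The fallback sets out from 5 and comes back at 7.
- Me(MeO)NH·HCl and AlMe3 (CH2Cl2, 0 °C) open the lactone to the (13Z)-15-hydroxy Weinreb amide F2, in which only the 15-OH is free.
- TBDPSCl and imidazole give the 15-O-TBDPS Weinreb amide F3.
- i-Bu2AlH (THF, −78 °C) gives the (13Z)-15-silyloxy-16-al F4.
- NaBH4 with CeCl3·7H2O (MeOH, −40 °C) reduces F4 to 7.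

Step 8. The deformylative enolate generation may be undermined by C2 enolisation or proton transfer that scrambles the enolate, by incomplete fragmentation, or by retro-aldol of the product. The fallback sets out from 11 and comes back at 13.
- Pinnick oxidation (NaClO2, NaH2PO4, 2-methyl-2-butene, t-BuOH–H2O) gives 15-O-TBDPS-3-oxo-ent-labda-8(17),13E-dien-19-oic acid F5.
- Decarboxylative chlorination with N-chlorosuccinimide (toluene, 0 °C) gives 15-O-TBDPS-4-chloro-19-nor-ent-labda-8(17),13E-dien-3-one F6 as C4 epimers.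
- SmI2 (divalent samarium, 2.2 equiv, THF, −78 °C) reduces the C–Cl bond to the same C3–C4 enolate, now bound to trivalent samarium. Monomeric formaldehyde traps it in a Reformatsky-type aldol on the β face to give 13.

**Further compounds**
F1 | step 2 | 14-O-acetyl-3,19-O-isopropylidene andrographolide | C=C1CC[C@H]2[C@@](C)(CC[C@H]3OC(C)(C)OC[C@@]23C)[C@@H]1C/C=C1/C(=O)OC[C@H]1OC(C)=O
F2 | step 4 | (13Z)-15-hydroxy-3,19-O-isopropylidene-ent-labda-8(17),13-dien-16-oic acid N-methoxy-N-methylamide | C=C1CC[C@H]2[C@@](C)(CC[C@H]3OC(C)(C)OC[C@@]23C)[C@@H]1CC/C(C(=O)N(C)OC)=C/CO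
F3 | step 4 | 15-O-TBDPS ether of F2 | C=C1CC[C@H]2[C@@](C)(CC[C@H]3OC(C)(C)OC[C@@]23C)[C@@H]1CC/C(C(=O)N(C)OC)=C/CO[Si](c1ccccc1)(c1ccccc1)C(C)(C)C
F4 | step 4 | (13Z)-15-O-TBDPS-3,19-O-isopropylidene-ent-labda-8(17),13-dien-16-al | C=C1CC[C@H]2[C@@](C)(CC[C@H]3OC(C)(C)OC[C@@]23C)[C@@H]1CC/C(C=O)=C/CO[Si](c1ccccc1)(c1ccccc1)C(C)(C)C
F5 | step 8 | 15-O-TBDPS-3-oxo-ent-labda-8(17),13E-dien-19-oic acid | C=C1CC[C@H]2[C@@](C)(CCC(=O)[C@@]2(C)C(=O)O)[C@@H]1CC/C(C)=C/CO[Si](c1ccccc1)(c1ccccc1)C(C)(C)C
F6 | step 8 | 15-O-TBDPS-4-chloro-19-nor-ent-labda-8(17),13E-dien-3-one (C4 epimers) | C=C1CC[C@H]2[C@@](C)(CCC(=O)C2(C)Cl)[C@@H]1CC/C(C)=C/CO[Si](c1ccccc1)(c1ccccc1)C(C)(C)C
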